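**Retrosynthetic overview**
1. Target ⇒ (E)-enone C=C by Claisen–Schmidt condensation of salicylaldehyde with 2',4'-dihydroxy-3'-[(S)-lavandulyl]acetophenone, carried in bis-silyl-masked form.
2. Prenyl arm ⇒ isopropylidene Wittig on a lactol ⇐ DIBAL-H ⇐ seven-membered aryl lactone (a latent CH2–CH=CMe2 plus phenol).
3. Key bond ArCH2–C*: the β-carbon of a carbene-bound homoenolate of (E)-4-methylpenta-2,4-dienal (donor, normally an acceptor carbon) joins the methylene of an o-quinone methide (acceptor) in an enantioselective formal [4+3] that sets the only stereocentre.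
4. o-Quinone methide ⇐ Mannich-base methiodide ⇐ 2',4'-dihydroxyacetophenone; dienal ⇐ methacrolein + Ph3P=CHCHO.
5. Rings: both benzene rings are bought; the only ring formed is the temporary benzoxepinone (key step), opened again in the Wittig step.

Assumption: the (5aR,10bS)-aminoindanol triazolium is assumed to direct attack to the Re face of the dienal β-carbon (giving the 4R lactone); if the first run shows the opposite sense, its commercial (5aS,10bR) antipode is used with nothing else changed.

**Step 1**
Reactants: 1 methacrolein; 2 (triphenylphosphoranylidene)acetaldehyde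
Product: 3 (2E)-4-methylpenta-2,4-dienal
Conditions: 1 (3 equiv), BHT (cat.), toluene, 75 °C, sealed, 18 h; fractional distillation
Reagents that add atoms: none
Why: Wittig olefination with the stabilised formylmethylene ylide gives the (E)-dienal, and the excess of volatile methacrolein suppresses a second homologation.

**Step 2**
Reactants: 4 2',4'-dihydroxyacetophenone
Product: 5 1-{3-[(dimethylamino)methyl]-2,4-dihydroxyphenyl}ethan-1-one
Conditions: 37% aq. CH2O (1.05 equiv), 40% aq. Me2NH (1.1 equiv), EtOH, 0 °C → rt, 16 h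
Reagents that add atoms: formaldehyde, C=O; dimethylamine, CNC
Why: Phenolic Mannich aminomethylation goes to C3, the ring carbon ortho to both hydroxyls and the most nucleophilic one, as in the 8-aminomethylation of 7-hydroxychromones.

**Step 3**
Reactants: 5 1-{3-[(dimethylamino)methyl]-2,4-dihydroxyphenyl}ethan-1-one; 3 (2E)-4-methylpenta-2,4-dienal
Product: 8 (4R)-7-acetyl-6-hydroxy-4-(prop-1-en-2-yl)-4,5-dihydro-1-benzoxepin-2(3H)-one, via trimethylammonium iodide 6 (not isolated), via o-quinone methide 7 (not isolated)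
Conditions: MeI (1.05 equiv), MeCN, rt, 3 h, evaporate; then 3 (1.5 equiv), (5aR,10bS)-N-mesityl aminoindanol-triazolium chloride (15 mol %), Cs2CO3 (1.3 equiv), 4 Å MS, THF, rt → 40 °C, 16 h
Reagents that add atoms: none
Why: Proposed new method: the sparingly soluble phenoxide betaine of 6 slowly loses NMe3 to release o-quinone methide 7 while the carbene turns dienal 3 into its Breslow-type homoenolate, whose β-carbon adds on its Re face (the other face is shielded by the indane of the catalyst) to the exocyclic CH2 of 7 with rearomatisation, after which the 4-phenoxide acylates the acyl azolium to close the seven-membered lactone and free the carbene, setting C4 as R (an O2-lactone isomer, if formed, converges at 13); β- rather than δ-attack is expected because only β-attack allows the ring-closing acylation that turns the catalyst over; closest known reaction type: NHC-catalysed enantioselective formal [4+3] annulation of enal homoenolates with in situ generated o-quinone methides to 4-substituted 4,5-dihydro-1-benzoxepin-2(3H)-ones.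

**Step 4**
Reactants: 8 (4R)-7-acetyl-6-hydroxy-4-(prop-1-en-2-yl)-4,5-dihydro-1-benzoxepin-2(3H)-one
Product: 10 (2RS,4R)-6-[(tert-butyldimethylsilyl)oxy]-7-{1-[(tert-butyldimethylsilyl)oxy]ethenyl}-4-(prop-1-en-2-yl)-2,3,4,5-tetrahydro-1-benzoxepin-2-ol, via bis-TBS lactone 9 (not isolated)
Conditions: TBSOTf (2.3 equiv), Et3N (3 equiv), CH2Cl2, 0 °C → rt, 1 h; evaporate, pentane extraction/filtration; then DIBAL-H (1.2 equiv), toluene, −78 °C, 1 h; Rochelle salt
Reagents that add atoms: tert-butyldimethylsilyl trifluoromethanesulfonate, CC(C)(C)[Si](C)(C)OS(=O)(=O)C(F)(F)F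
Why: Soft enolisation/silylation masks the methyl ketone as its silyl enol ether and the phenol as its silyl ether, so that DIBAL-H partial reduction touches only the aryl lactone and stops at the aluminium hemiacetal (as for dihydrocoumarin → chromanol); C4 is β to the carbonyl and cannot epimerise.

**Step 5**
Reactants: 10 (2RS,4R)-6-[(tert-butyldimethylsilyl)oxy]-7-{1-[(tert-butyldimethylsilyl)oxy]ethenyl}-4-(prop-1-en-2-yl)-2,3,4,5-tetrahydro-1-benzoxepin-2-ol
Product: 11 3-[(tert-butyldimethylsilyl)oxy]-4-{1-[(tert-butyldimethylsilyl)oxy]ethenyl}-2-[(2S)-5-methyl-2-(prop-1-en-2-yl)hex-4-en-1-yl]phenol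
Conditions: i-PrPPh3+ I− (2.6 equiv), n-BuLi (2.5 equiv), THF, 0 °C; then 10, −78 → 0 °C, 2 h
Reagents that add atoms: isopropyltriphenylphosphonium iodide, CC(C)[P+](c1ccccc1)(c1ccccc1)c1ccccc1.[I-]
Why: Wittig olefination of the ring-opened hydroxy-aldehyde tautomer with the non-stabilised isopropylidene ylide builds the prenyl arm and frees the phenol; the silyl enol ether and aryl silyl ether are inert, and the stereocentre (β to the aldehyde) is untouched, its descriptor changing from R to S only through CIP priorities.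

**Step 6**
Reactants: 11 3-[(tert-butyldimethylsilyl)oxy]-4-{1-[(tert-butyldimethylsilyl)oxy]ethenyl}-2-[(2S)-5-methyl-2-(prop-1-en-2-yl)hex-4-en-1-yl]phenol; 12 salicylaldehyde
Product: 14 (2E)-1-{2,4-dihydroxy-3-[(2S)-5-methyl-2-(prop-1-en-2-yl)hex-4-en-1-yl]phenyl}-3-(2-hydroxyphenyl)prop-2-en-1-one, via desilylated acetophenone 13 (not isolated)
Conditions: 12 (2 equiv), 50% aq. KOH (20 equiv), EtOH, Ar, rt, 36 h; then 1 M HCl to pH 5, 0 °C
Reagents that add atoms: none
Why: Hydroxide cleaves the aryl silyl ether and the silyl enol ether to the phenolate/enolate of 13, which undergoes Claisen–Schmidt aldol condensation with salicylaldehyde and E1cB dehydration to the thermodynamic (E)-enone; the lavandulyl alkenes and the remote stereocentre are stable to base.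

**Compound list**
1 | methacrolein (2-methylprop-2-enal) | CC(=C)C=O | starting material
2 | (triphenylphosphoranylidene)acetaldehyde | O=CC=P(c1ccccc1)(c1ccccc1)c1ccccc1 | starting material
3 | (2E)-4-methylpenta-2,4-dienal | CC(=C)/C=C/C=O | intermediate
4 | 2',4'-dihydroxyacetophenone (1-(2,4-dihydroxyphenyl)ethan-1-one) | CC(=O)c1ccc(O)cc1O | starting material
5 | 1-{3-[(dimethylamino)methyl]-2,4-dihydroxyphenyl}ethan-1-one | CC(=O)c1ccc(O)c(CN(C)C)c1O | intermediate
6 | (3-acetyl-2,6-dihydroxyphenyl)-N,N,N-trimethylmethanaminium iodide | CC(=O)c1ccc(O)c(C[N+](C)(C)C)c1O.[I-] | intermediate (not isolated)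
7 | 4-acetyl-3-hydroxy-2-methylidenecyclohexa-3,5-dien-1-one (o-quinone methide) | CC(=O)C1=C(O)C(=C)C(=O)C=C1 | intermediate (not isolated)
8 | (4R)-7-acetyl-6-hydroxy-4-(prop-1-en-2-yl)-4,5-dihydro-1-benzoxepin-2(3H)-one | CC(=O)c1ccc2OC(=O)C[C@H](C(C)=C)Cc2c1O | intermediate
9 | (4R)-6-[(tert-butyldimethylsilyl)oxy]-7-{1-[(tert-butyldimethylsilyl)oxy]ethenyl}-4-(prop-1-en-2-yl)-4,5-dihydro-1-benzoxepin-2(3H)-one | C=C(O[Si](C)(C)C(C)(C)C)c1ccc2OC(=O)C[C@H](C(C)=C)Cc2c1O[Si](C)(C)C(C)(C)C | intermediate (not isolated)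
10 | (2RS,4R)-6-[(tert-butyldimethylsilyl)oxy]-7-{1-[(tert-butyldimethylsilyl)oxy]ethenyl}-4-(prop-1-en-2-yl)-2,3,4,5-tetrahydro-1-benzoxepin-2-ol (C2 epimers) | C=C(O[Si](C)(C)C(C)(C)C)c1ccc2OC(O)C[C@H](C(C)=C)Cc2c1O[Si](C)(C)C(C)(C)C | intermediate
11 | 3-[(tert-butyldimethylsilyl)oxy]-4-{1-[(tert-butyldimethylsilyl)oxy]ethenyl}-2-[(2S)-5-methyl-2-(prop-1-en-2-yl)hex-4-en-1-yl]phenol | C=C(C)[C@@H](CC=C(C)C)Cc1c(O)ccc(C(=C)O[Si](C)(C)C(C)(C)C)c1O[Si](C)(C)C(C)(C)C | intermediate
12 | salicylaldehyde (2-hydroxybenzaldehyde) | O=Cc1ccccc1O | starting material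
13 | 1-{2,4-dihydroxy-3-[(2S)-5-methyl-2-(prop-1-en-2-yl)hex-4-en-1-yl]phenyl}ethan-1-one | C=C(C)[C@@H](CC=C(C)C)Cc1c(O)ccc(C(C)=O)c1O | intermediate (not isolated)
14 | (2E)-1-{2,4-dihydroxy-3-[(2S)-5-methyl-2-(prop-1-en-2-yl)hex-4-en-1-yl]phenyl}-3-(2-hydroxyphenyl)prop-2-en-1-one | C=C(C)[C@@H](CC=C(C)C)Cc1c(O)ccc(C(=O)/C=C/c2ccccc2O)c1O | target

**Totals**
Total step count: 6. Longest linear sequence: 5 (4 → 5 → 8 → 10 → 11 → 14).

**Three steps most likely to fail**

Step 3 (carbene alkylation by the quinone methide, protonation of the homoenolate by the free phenols, δ-attack, low ee). The fallback sets out from 5 and comes back at 8. Both phenols of 5 are silylated (TBSCl, imidazole, DMF) to give the bis-silyl Mannich base F1. Ethyl chloroformate (toluene, rt) then cleaves the benzylic C–N bond to give the benzylic chloride F2. F2 is a proton-free, fluoride-triggered quinone methide precursor of the kind used in the known [4+3]. It is combined with 3 and the same triazolium salt under CsF/18-crown-6 (3 equiv) in THF; the excess fluoride also removes the second silyl ether, so the product is 8.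

Step 4 (incomplete enol silylation leading to ketone reduction, over-reduction of the aryl lactone to the diol). The fallback sets out from 8 and comes back at 13. No protection is used. Excess DIBAL-H (4 equiv, CH2Cl2, −78 °C) reduces the lactone to the lactol and the ketone to the carbinol, giving the lactol carbinol F3. Wittig reaction with excess Ph3P=CMe2 gives the hydroxyethyl lavandulyl resorcinol F4. Activated MnO2 (CH2Cl2, rt) re-oxidises the benzylic secondary alcohol, which is activated by the ortho and para hydroxyls, to the aryl methyl ketone 13. Compound 13 is then isolated and condensed with 12 under the step 6 conditions.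

Step 6 (the ionised salicylaldehyde is a poor electrophile, so conversion may be low). The fallback sets out from 11 and 12 and comes back at 14. Compound 12 is protected (MOMCl, i-Pr2NEt, CH2Cl2) as 2-(methoxymethoxy)benzaldehyde F5, whose non-ionised formyl group is far more electrophilic. Condensation with 11 under KOH/EtOH (silyl groups lost in situ as before) gives the MOM-protected chalcone F6. 3 M HCl/MeOH at rt then removes the MOM group to give 14.

**Further compounds**
F1 | step 3 | 1-{2,4-bis[(tert-butyldimethylsilyl)oxy]-3-[(dimethylamino)methyl]phenyl}ethan-1-one | CC(=O)c1ccc(O[Si](C)(C)C(C)(C)C)c(CN(C)C)c1O[Si](C)(C)C(C)(C)C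
F2 | step 3 | 1-{2,4-bis[(tert-butyldimethylsilyl)oxy]-3-(chloromethyl)phenyl}ethan-1-one | CC(=O)c1ccc(O[Si](C)(C)C(C)(C)C)c(CCl)c1O[Si](C)(C)C(C)(C)C
F3 | step 4 | (4R)-7-(1-hydroxyethyl)-4-(prop-1-en-2-yl)-2,3,4,5-tetrahydro-1-benzoxepine-2,6-diol (epimers at C2 and at the carbinol) | CC(O)c1ccc2OC(O)C[C@H](C(C)=C)Cc2c1O
F4 | step 4 | 4-(1-hydroxyethyl)-2-[(2S)-5-methyl-2-(prop-1-en-2-yl)hex-4-en-1-yl]benzene-1,3-diol | C=C(C)[C@@H](CC=C(C)C)Cc1c(O)ccc(C(C)O)c1O
F5 | step 6 | 2-(methoxymethoxy)benzaldehyde | COCOc1ccccc1C=O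
F6 | step 6 | (2E)-1-{2,4-dihydroxy-3-[(2S)-5-methyl-2-(prop-1-en-2-yl)hex-4-en-1-yl]phenyl}-3-[2-(methoxymethoxy)phenyl]prop-2-en-1-one | C=C(C)[C@@H](CC=C(C)C)Cc1c(O)ccc(C(=O)/C=C/c2ccccc2OCOC)c1O
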